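**Retrosynthetic overview**

1. The last two events are a catalyst-controlled epoxidation of the C3=C4 olefin (sets C3 and C4) and a reagent-controlled reduction of a C7 ketone (sets C7) on a macrocyclic α-methylene lactone.
2. Key step: an indium Barbier macrocyclisation of an open-chain (Z)-2-(bromomethyl)enoate onto an α-hydroxy aldehyde forms the C1–C14 bond, the 14-membered ring and, by lactonisation, the cis-fused α-methylene-γ-lactone; chelation by the C13 hydroxyl sets C14 and C1.
3. The open chain comes from a Nozaki–Hiyama–Kishi union at C7–C8 of a west 2-bromoalkene (C8–C14) with an east aldehyde (C1–C7 plus the acrylate carbons).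
4. West: catalytic asymmetric Z-crotylboration of glyoxal mono(dimethyl acetal) (sets C12 and C13), then hydroboration and copper-catalysed coupling with 2,3-dibromopropene. East: Negishi carboalumination/ethylene oxide on a pentynyl silyl ether, then vinylalumination with methyl propiolate.
5. Ring order: carbocycle, then γ-lactone (same operation), epoxide last.

Convention (one line): cembrane numbering is used for the target and late intermediates: C1 = ring CH bearing C15 (C16 = lactone C=O, C17 = its CH2), C3/C4 = epoxide carbons (C18 methyl on C4), C7 = carbinol, C8 (=C19H2), C12 (C20 methyl), C13 = CHOAc, C14 = lactone CH–O; the target is (1S,3R,4R,7R,12S,13R,14R).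

**Route**

Step 1
Reactants: 1 2,2-dimethoxyacetaldehyde (anhydrous); 2 (Z)-crotylboronic acid pinacol ester
Product: 3 (2R,3S)-1,1-dimethoxy-3-methylpent-4-en-2-ol
Conditions: (R)-TRIP [(R)-3,3'-bis(2,4,6-triisopropylphenyl)-1,1'-binaphthyl-2,2'-diyl hydrogen phosphate] (5 mol %), 4 Å MS, toluene, −30 °C; aq. NaHCO3
Reagents that add atoms: none
Why: Chiral phosphoric acid-catalysed crotylboration through a closed chair transition state, in which the Z-boronate gives the syn methyl/hydroxyl pair and the (R)-acid is chosen to select the aldehyde face leading to 13R,12S (the (S)-acid would give ent-3).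

Step 2
Reactants: 3 (2R,3S)-1,1-dimethoxy-3-methylpent-4-en-2-ol
Product: 4 (2R,3S)-1,1-dimethoxy-3-methyl-2-(triethylsilyloxy)pent-4-ene
Conditions: TESCl, imidazole, CH2Cl2, 0 °C → rt
Reagents that add atoms: chlorotriethylsilane, CC[Si](Cl)(CC)CC
Why: Standard silylation of the secondary alcohol, which keeps it out of the borane, organocopper and chromium steps and is removed together with the acetal in step 12.

Step 3
Reactants: 4 (2R,3S)-1,1-dimethoxy-3-methyl-2-(triethylsilyloxy)pent-4-ene; 5 2,3-dibromopropene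
Product: 7 (6S,7R)-2-bromo-8,8-dimethoxy-6-methyl-7-(triethylsilyloxy)oct-1-ene, via B-alkyl-9-BBN 6 (not isolated)
Conditions: 9-BBN, THF, 0 °C → rt; then KOt-Bu, CuOAc (10 mol %), 5, THF, rt
Reagents that add atoms: none
Why: Anti-Markovnikov hydroboration of the only alkene, then copper-catalysed allyl–alkyl coupling of the tert-butoxyborate at the allylic C–Br bond of 5 (both allyl termini give the same 2-bromoalkene and the vinylic bromide is inert), which installs C8, C9 and C19.

Step 4
Reactants: 8 tert-butyldimethyl(pent-4-yn-1-yloxy)silane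
Product: 10 (E)-7-(tert-butyldimethylsilyloxy)-4-methylhept-3-en-1-ol, via alkenylalane 9 (not isolated)
Conditions: Me3Al, Cp2ZrCl2 (25 mol %), CH2Cl2, 0 °C → rt; then n-BuLi, THF, −30 °C; ethylene oxide, −30 → 0 °C
Reagents that add atoms: trimethylaluminium, C[Al](C)C; ethylene oxide, C1CO1
Why: Negishi zirconium-catalysed syn-carboalumination puts the new methyl and the aluminium cis on the alkyne, and the derived alanate opens ethylene oxide with retention of alkene geometry, fixing the E-trisubstituted C3=C4 olefin.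

Step 5
Reactants: 10 (E)-7-(tert-butyldimethylsilyloxy)-4-methylhept-3-en-1-ol
Product: 11 (E)-7-(tert-butyldimethylsilyloxy)-4-methylhept-3-enal
Conditions: Dess–Martin periodinane, NaHCO3, CH2Cl2, 0 °C (used crude)
Reagents that add atoms: none
Why: Buffered Dess–Martin oxidation gives the β,γ-unsaturated aldehyde without base-induced migration of the double bond into conjugation.

Step 6
Reactants: 11 (E)-7-(tert-butyldimethylsilyloxy)-4-methylhept-3-enal; 12 methyl propiolate
Product: 14 methyl (5E)-9-(tert-butyldimethylsilyloxy)-3-hydroxy-6-methyl-2-methylidenenon-5-enoate (racemic at C-3), via vinylalane 13 (not isolated)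
Conditions: i-Bu2AlH, N-methylmorpholine N-oxide, THF, 0 °C (with 12); then 11, 0 °C → rt
Reagents that add atoms: none
Why: Vinylalumination (conjugate hydroalumination of the propiolate to the α-alanyl acrylate, then 1,2-addition to the aldehyde) gives the Baylis–Hillman-type adduct under amine-free conditions that do not isomerise the aldehyde; the new carbinol centre is erased in step 11.

Step 7
Reactants: 14 methyl (5E)-9-(tert-butyldimethylsilyloxy)-3-hydroxy-6-methyl-2-methylidenenon-5-enoate
Product: 15 methyl (5E)-3,9-dihydroxy-6-methyl-2-methylidenenon-5-enoate (racemic)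
Conditions: HF·pyridine, pyridine, THF, 0 °C → rt
Reagents that add atoms: none
Why: Buffered fluoride desilylation of the primary silyl ether leaves the acrylate and the allylic alcohol untouched.

Step 8
Reactants: 15 methyl (5E)-3,9-dihydroxy-6-methyl-2-methylidenenon-5-enoate
Product: 16 methyl (5E)-3-hydroxy-6-methyl-2-methylidene-9-oxonon-5-enoate (racemic)
Conditions: TEMPO (2,2,6,6-tetramethylpiperidin-1-oxyl, 10 mol %), PhI(OAc)2, CH2Cl2, rt
Reagents that add atoms: none
Why: Oxoammonium (TEMPO/PhI(OAc)2) oxidation is selective for the primary alcohol over the hindered, electron-poor secondary allylic alcohol.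

Step 9
Reactants: 7 (6S,7R)-2-bromo-8,8-dimethoxy-6-methyl-7-(triethylsilyloxy)oct-1-ene; 16 methyl (5E)-3-hydroxy-6-methyl-2-methylidene-9-oxonon-5-enoate
Product: 17 methyl (5E,14S,15R)-3,9-dihydroxy-16,16-dimethoxy-6,14-dimethyl-2,10-dimethylidene-15-(triethylsilyloxy)hexadec-5-enoate (C-3/C-9 epimer mixture)
Conditions: CrCl2 (5 equiv), NiCl2 (2 mol %), DMSO, rt
Reagents that add atoms: none
Why: Nozaki–Hiyama–Kishi coupling (nickel-catalysed formation of the alkenylchromium from the 2-bromoalkene and its chemoselective addition to the aldehyde) joins C7 to C8 in the presence of the free hydroxyl, acrylate, acetal and silyl ether; the C7 configuration is irrelevant because this carbinol is oxidised in step 10.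

Step 10
Reactants: 17 methyl (5E,14S,15R)-3,9-dihydroxy-16,16-dimethoxy-6,14-dimethyl-2,10-dimethylidene-15-(triethylsilyloxy)hexadec-5-enoate
Product: 18 methyl (5E,14S,15R)-3-hydroxy-16,16-dimethoxy-6,14-dimethyl-2,10-dimethylidene-9-oxo-15-(triethylsilyloxy)hexadec-5-enoate (C-3 epimers)
Conditions: MnO2 (activated, excess), CH2Cl2, rt
Reagents that add atoms: none
Why: Manganese dioxide oxidises the electron-rich allylic C7 alcohol to the enone while the electron-poor allylic alcohol next to the acrylate reacts far more slowly, so the two hydroxyls are told apart without protecting groups.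

Step 11
Reactants: 18 methyl (5E,14S,15R)-3-hydroxy-16,16-dimethoxy-6,14-dimethyl-2,10-dimethylidene-9-oxo-15-(triethylsilyloxy)hexadec-5-enoate
Product: 19 methyl (2Z,5E,14S,15R)-2-(bromomethyl)-16,16-dimethoxy-6,14-dimethyl-10-methylidene-9-oxo-15-(triethylsilyloxy)hexadeca-2,5-dienoate
Conditions: NBS, Me2S, CH2Cl2, −20 → 0 °C
Reagents that add atoms: N-bromosuccinimide, O=C1CCC(=O)N1Br
Why: Corey–Kim-type activation of the Baylis–Hillman alcohol and SN2′ delivery of bromide give the favoured (Z)-2-(bromomethyl)enoate and remove the stereocentre at C1; the reagent spares non-allylic hydroxyls and silyl ethers.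

Step 12
Reactants: 19 methyl (2Z,5E,14S,15R)-2-(bromomethyl)-16,16-dimethoxy-6,14-dimethyl-10-methylidene-9-oxo-15-(triethylsilyloxy)hexadeca-2,5-dienoate
Product: 22 (1S,3E,12S,13R,14R)-13-hydroxy-7-oxocembra-3,8(19),15(17)-trien-16,14-olide, via hydroxy aldehyde 20 (not isolated), via hydroxy ester 21 (not isolated)
Conditions: 1 M aq. HBr, THF, rt; then NaHCO3 to pH 3, indium powder (3 equiv), THF/H2O 1:1 (1 mM), rt
Reagents that add atoms: water, O
Why: Proposed new method: aqueous acid unmasks the α-hydroxy aldehyde and indium metal converts the allylic bromide into a γ-substituted 2-(methoxycarbonyl)allylindium that adds through its γ-carbon (C1) to C14 in a chair transition state on the aldehyde face fixed by chelation of trivalent indium between the C13 hydroxyl and the carbonyl oxygen, so the Z-reagent gives the 1,14-syn and the chelate the 13,14-syn relationship (1S,14R) and the γ-hydroxy ester closes to the cis-lactone, while addition to the C7 ketone would need a seven-membered ring holding an E-olefin; the closest known reactions are the intermolecular indium-mediated aqueous Barbier allylation of α-hydroxy aldehydes with (Z)-2-(bromomethyl)alk-2-enoates (syn,syn adducts, cis-α-methylene-γ-lactones) and macrocyclising allylations with CrCl2.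

Step 13
Reactants: 22 (1S,3E,12S,13R,14R)-13-hydroxy-7-oxocembra-3,8(19),15(17)-trien-16,14-olide
Product: 23 (1S,3E,12S,13R,14R)-13-acetoxy-7-oxocembra-3,8(19),15(17)-trien-16,14-olide
Conditions: Ac2O, pyridine, DMAP (cat.), CH2Cl2, 0 °C → rt
Reagents that add atoms: acetic anhydride, CC(=O)OC(C)=O
Why: DMAP-catalysed acylation of the only remaining hydroxyl (C13).

Step 14
Reactants: 23 (1S,3E,12S,13R,14R)-13-acetoxy-7-oxocembra-3,8(19),15(17)-trien-16,14-olide
Product: 24 (1S,3R,4R,12S,13R,14R)-13-acetoxy-3,4-epoxy-7-oxocembra-8(19),15(17)-dien-16,14-olide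
Conditions: D-fructose-derived Shi ketone (1,2:4,5-di-O-isopropylidene-β-D-erythro-2,3-hexodiulo-2,6-pyranose, 30 mol %), KHSO5 (as 2KHSO5·KHSO4·K2SO4), K2CO3, Bu4NHSO4, MeCN/CH2(OMe)2/aq. Na2B4O7 buffer (pH 10.5), 0 °C
Reagents that add atoms: potassium peroxymonosulfate, [K+].[O-]S(=O)(=O)OO
Why: Shi asymmetric epoxidation, in which the chiral dioxirane reacts only with the electron-rich E-trisubstituted C3=C4 olefin (the enone and the α-methylene lactone are electron-poor) through a spiro transition state that gives the (R,R)-epoxide from E-trisubstituted alkenes with this catalyst enantiomer.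

Step 15
Reactants: 24 (1S,3R,4R,12S,13R,14R)-13-acetoxy-3,4-epoxy-7-oxocembra-8(19),15(17)-dien-16,14-olide
Product: 25 (1S,3R,4R,7R,12S,13R,14R)-13-acetoxy-3,4-epoxy-7-hydroxycembra-8(19),15(17)-dien-16,14-olide (CNP0230083.2)
Conditions: (S)-2-methyl-CBS-oxazaborolidine (0.5 equiv), catecholborane, toluene, −78 °C; then MeOH
Reagents that add atoms: none
Why: Corey–Bakshi–Shibata 1,2-reduction, in which the oxazaborolidine binds the ketone with the α-branched alkenyl side (C8) as the large group and delivers hydride to give the 7R allylic alcohol under reagent control, leaving the lactone, acetate and epoxide untouched.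

**Compound list**

1 | 2,2-dimethoxyacetaldehyde | COC(OC)C=O | starting material
2 | (Z)-crotylboronic acid pinacol ester | C/C=C\CB1OC(C)(C)C(C)(C)O1 | starting material
3 | (2R,3S)-1,1-dimethoxy-3-methylpent-4-en-2-ol | C=C[C@H](C)[C@@H](O)C(OC)OC | intermediate
4 | (2R,3S)-1,1-dimethoxy-3-methyl-2-(triethylsilyloxy)pent-4-ene | C=C[C@H](C)[C@@H](O[Si](CC)(CC)CC)C(OC)OC | intermediate
5 | 2,3-dibromopropene | C=C(Br)CBr | starting material
6 | 9-[(3S,4R)-5,5-dimethoxy-3-methyl-4-(triethylsilyloxy)pentyl]-9-borabicyclo[3.3.1]nonane | C1CCC2CCCC1B2CC[C@H](C)[C@@H](O[Si](CC)(CC)CC)C(OC)OC | intermediate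
7 | (6S,7R)-2-bromo-8,8-dimethoxy-6-methyl-7-(triethylsilyloxy)oct-1-ene | C=C(Br)CCC[C@H](C)[C@@H](O[Si](CC)(CC)CC)C(OC)OC | intermediate
8 | tert-butyldimethyl(pent-4-yn-1-yloxy)silane | C#CCCCO[Si](C)(C)C(C)(C)C | starting material
9 | (E)-[5-(tert-butyldimethylsilyloxy)-2-methylpent-1-en-1-yl]dimethylalane | C[Al](C)/C=C(\C)CCCO[Si](C)(C)C(C)(C)C | intermediate
10 | (E)-7-(tert-butyldimethylsilyloxy)-4-methylhept-3-en-1-ol | OCC/C=C(\C)CCCO[Si](C)(C)C(C)(C)C | intermediate
11 | (E)-7-(tert-butyldimethylsilyloxy)-4-methylhept-3-enal | O=CC/C=C(\C)CCCO[Si](C)(C)C(C)(C)C | intermediate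
12 | methyl propiolate | C#CC(=O)OC | starting material
13 | methyl 2-(diisobutylalanyl)prop-2-enoate | COC(=O)C(=C)[Al](CC(C)C)CC(C)C | intermediate
14 | methyl (5E)-9-(tert-butyldimethylsilyloxy)-3-hydroxy-6-methyl-2-methylidenenon-5-enoate (racemic at C-3) | COC(=O)C(=C)C(O)C/C=C(\C)CCCO[Si](C)(C)C(C)(C)C | intermediate
15 | methyl (5E)-3,9-dihydroxy-6-methyl-2-methylidenenon-5-enoate (racemic) | COC(=O)C(=C)C(O)C/C=C(\C)CCCO | intermediate
16 | methyl (5E)-3-hydroxy-6-methyl-2-methylidene-9-oxonon-5-enoate (racemic) | COC(=O)C(=C)C(O)C/C=C(\C)CCC=O | intermediate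
17 | methyl (5E,14S,15R)-3,9-dihydroxy-16,16-dimethoxy-6,14-dimethyl-2,10-dimethylidene-15-(triethylsilyloxy)hexadec-5-enoate (C-3/C-9 epimer mixture) | C=C(CCC[C@H](C)[C@@H](O[Si](CC)(CC)CC)C(OC)OC)C(O)CC/C(C)=C/CC(O)C(=C)C(=O)OC | intermediate
18 | methyl (5E,14S,15R)-3-hydroxy-16,16-dimethoxy-6,14-dimethyl-2,10-dimethylidene-9-oxo-15-(triethylsilyloxy)hexadec-5-enoate (C-3 epimers) | C=C(CCC[C@H](C)[C@@H](O[Si](CC)(CC)CC)C(OC)OC)C(=O)CC/C(C)=C/CC(O)C(=C)C(=O)OC | intermediate
19 | methyl (2Z,5E,14S,15R)-2-(bromomethyl)-16,16-dimethoxy-6,14-dimethyl-10-methylidene-9-oxo-15-(triethylsilyloxy)hexadeca-2,5-dienoate | C=C(CCC[C@H](C)[C@@H](O[Si](CC)(CC)CC)C(OC)OC)C(=O)CC/C(C)=C/C/C=C(\CBr)C(=O)OC | intermediate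
20 | methyl (2Z,5E,14S,15R)-2-(bromomethyl)-15-hydroxy-6,14-dimethyl-10-methylidene-9,16-dioxohexadeca-2,5-dienoate | C=C(CCC[C@H](C)[C@@H](O)C=O)C(=O)CC/C(C)=C/C/C=C(\CBr)C(=O)OC | intermediate
21 | methyl 2-[(1S,2R,3R,4S,12E)-2,3-dihydroxy-4,12-dimethyl-8-methylidene-9-oxocyclotetradec-12-en-1-yl]prop-2-enoate | C=C1CCC[C@H](C)[C@@H](O)[C@H](O)[C@H](C(=C)C(=O)OC)C/C=C(\C)CCC1=O | intermediate
22 | (1S,3E,12S,13R,14R)-13-hydroxy-7-oxocembra-3,8(19),15(17)-trien-16,14-olide | C=C1CCC[C@H](C)[C@@H](O)[C@@H]2OC(=O)C(=C)[C@@H]2C/C=C(\C)CCC1=O | intermediate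
23 | (1S,3E,12S,13R,14R)-13-acetoxy-7-oxocembra-3,8(19),15(17)-trien-16,14-olide | C=C1CCC[C@H](C)[C@@H](OC(C)=O)[C@@H]2OC(=O)C(=C)[C@@H]2C/C=C(\C)CCC1=O | intermediate
24 | (1S,3R,4R,12S,13R,14R)-13-acetoxy-3,4-epoxy-7-oxocembra-8(19),15(17)-dien-16,14-olide | C=C1CCC[C@H](C)[C@@H](OC(C)=O)[C@@H]2OC(=O)C(=C)[C@@H]2C[C@H]2O[C@]2(C)CCC1=O | intermediate
25 | (1S,3R,4R,7R,12S,13R,14R)-13-acetoxy-3,4-epoxy-7-hydroxycembra-8(19),15(17)-dien-16,14-olide (CNP0230083.2) | C=C1CCC[C@H](C)[C@@H](OC(C)=O)[C@@H]2OC(=O)C(=C)[C@@H]2C[C@H]2O[C@]2(C)CC[C@H]1O | target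

**Step count and risks**

Total: 15 steps (west branch steps 1–3, east branch steps 4–8, joint sequence steps 9–15). Longest linear sequence: 12 steps (8 → 25, steps 4–15).

The three steps most likely to fail:

Step 12 (Barbier macrocyclisation). Risks are oligomerisation at the dilution needed, epimerisation of the α-hydroxy aldehyde at C13, and ring strain overriding the chelate/chair control. The fallback reverses the order of the two carbonyl additions; it sets out from 14 (with 7) and returns at 22. NBS/Me2S converts 14 into the silyl ether bromide F1. Intermolecular indium Barbier coupling of F1 with 7 (same aqueous HBr unmasking, then indium powder in THF/H2O at normal concentration) gives the cis-lactone vinyl bromide F2. HF·pyridine gives the diol F3, and TEMPO/PhI(OAc)2 oxidises only its primary alcohol to the aldehyde F4. CrCl2/NiCl2 then closes the ring at C7–C8 to the macrocyclic diol F5 (C-7 epimers), and MnO2 oxidises the allylic hydroxyl to give 22.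

Step 14 (epoxidation on the macrocycle). The ring conformation may expose only one olefin face and override the catalyst. The fallback sets out from 23 and returns at 24; it uses a halohydrin detour, which places oxygen on the face opposite to the one the electrophile attacks. NBS in aqueous THF gives the bromohydrin F6 (Br at C3, OH at C4), and DBU in CH2Cl2 closes it with inversion at C3 to 24.

Step 15 (reduction of the macrocyclic enone). Substrate bias may oppose the oxazaborolidine, or 1,4-reduction may compete. The fallback sets out from 24 and returns at 25; it uses substrate control followed by inversion. NaBH4/CeCl3·7H2O in MeOH at −78 °C gives the allylic alcohol; if this is the 7S epimer F7, Mitsunobu reaction with formic acid (PPh3, diisopropyl azodicarboxylate) gives the 7R formate F8, which KHCO3 in MeOH/H2O cleaves selectively in the presence of the C13 acetate to give 25.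

**Further compounds**

F1 | step 12 | methyl (2Z,5E)-2-(bromomethyl)-9-(tert-butyldimethylsilyloxy)-6-methylnona-2,5-dienoate | COC(=O)/C(CBr)=C/C/C=C(\C)CCCO[Si](C)(C)C(C)(C)C
F2 | step 12 | (4S,5R)-5-[(1R,2S)-6-bromo-1-hydroxy-2-methylhept-6-en-1-yl]-4-[(2E)-6-(tert-butyldimethylsilyloxy)-3-methylhex-2-en-1-yl]-3-methylideneoxolan-2-one | C=C(Br)CCC[C@H](C)[C@@H](O)[C@@H]1OC(=O)C(=C)[C@@H]1C/C=C(\C)CCCO[Si](C)(C)C(C)(C)C
F3 | step 12 | (4S,5R)-5-[(1R,2S)-6-bromo-1-hydroxy-2-methylhept-6-en-1-yl]-4-[(2E)-6-hydroxy-3-methylhex-2-en-1-yl]-3-methylideneoxolan-2-one | C=C(Br)CCC[C@H](C)[C@@H](O)[C@@H]1OC(=O)C(=C)[C@@H]1C/C=C(\C)CCCO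
F4 | step 12 | aldehyde of F3 (primary alcohol oxidised to CHO; same (4S,5R)-lactone, (1R,2S) side chain and E-olefin) | C=C(Br)CCC[C@H](C)[C@@H](O)[C@@H]1OC(=O)C(=C)[C@@H]1C/C=C(\C)CCC=O
F5 | step 12 | (1S,3E,12S,13R,14R)-7,13-dihydroxycembra-3,8(19),15(17)-trien-16,14-olide (C-7 epimers) | C=C1CCC[C@H](C)[C@@H](O)[C@@H]2OC(=O)C(=C)[C@@H]2C/C=C(\C)CCC1O
F6 | step 14 | (1S,3S,4R,12S,13R,14R)-13-acetoxy-3-bromo-4-hydroxy-7-oxocembra-8(19),15(17)-dien-16,14-olide | C=C1CCC[C@H](C)[C@@H](OC(C)=O)[C@@H]2OC(=O)C(=C)[C@@H]2C[C@H](Br)[C@](C)(O)CCC1=O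
F7 | step 15 | (1S,3R,4R,7S,12S,13R,14R)-13-acetoxy-3,4-epoxy-7-hydroxycembra-8(19),15(17)-dien-16,14-olide | C=C1CCC[C@H](C)[C@@H](OC(C)=O)[C@@H]2OC(=O)C(=C)[C@@H]2C[C@H]2O[C@]2(C)CC[C@@H]1O
F8 | step 15 | (1S,3R,4R,7R,12S,13R,14R)-13-acetoxy-3,4-epoxy-7-formyloxycembra-8(19),15(17)-dien-16,14-olide | C=C1CCC[C@H](C)[C@@H](OC(C)=O)[C@@H]2OC(=O)C(=C)[C@@H]2C[C@H]2O[C@]2(C)CC[C@H]1OC=O
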